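**Retrosynthetic overview**
- Ester C–O bond, made last: enzyme-catalysed, protecting-group-free esterification of the side-chain primary alcohol with 4-methylpent-3-enoic acid.
- Terminal C7′–O bond: (E)-selective allylic C–H hydroxylation of a prenyl end; the new hydroxyl then anchors the catalyst-controlled hydrogenation that sets C6′.
- C3′–C4′ bond and the C2′ stereocentre: proposed copper-hydride hydroallylation of an isopropenyl tetralin with a tertiary allylic carbonate.
- Benzene ring (the only ring formed): Diels–Alder reaction of a 2-ethoxydiene with methyl propiolate, then dehydrogenation.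
- Cyclohexane ring: taken from the chiral pool as (2R,5R)-dihydrocarvone, which carries both ring stereocentres; ring order is cyclohexane (given), then benzene.

Side-chain carbons are numbered as in the heptan-2-yl name (C1′ to C7′; C2′ is bonded to the ring, C7′ carries oxygen).

Assumption: compound 1 is the pure trans-(2R,5R) isomer, the main component (about four fifths) of commercial (+)-dihydrocarvone; any cis isomer is removed by chromatography at the start or as the minor diastereomer once the arene is formed.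
Assumption: the ligand antipodes named in steps 5 and 7 are those that give the configuration drawn; if the sense of induction is the reverse, the mirror-image ligand is used.

**Route**

Step 1
Reactants: 1 (2R,5R)-2-methyl-5-(prop-1-en-2-yl)cyclohexan-1-one
Product: 2 (3R,6R)-6-methyl-3-(prop-1-en-2-yl)cyclohex-1-en-1-yl trifluoromethanesulfonate
Conditions: LiN(iPr)2 (LDA, 1.1 equiv), THF, −78 °C; then PhNTf2, −78 to 0 °C
Reagents that add atoms: N-phenylbis(trifluoromethanesulfonimide) (PhNTf2), O=S(=O)(N(c1ccccc1)S(=O)(=O)C(F)(F)F)C(F)(F)F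
Why: Kinetic deprotonation by the hindered amide removes a proton from the unsubstituted C6 methylene and O-sulfonylation of the less substituted lithium enolate gives the enol triflate (enolate triflation) without touching the C2 or C5 stereocentres.

Step 2
Reactants: 2 (3R,6R)-6-methyl-3-(prop-1-en-2-yl)cyclohex-1-en-1-yl trifluoromethanesulfonate; 3 tributyl(1-ethoxyethenyl)stannane
Product: 4 (3R,6R)-1-(1-ethoxyethenyl)-6-methyl-3-(prop-1-en-2-yl)cyclohex-1-ene
Conditions: Pd(PPh3)4 (5 mol%), LiCl (3 equiv), THF, 65 °C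
Reagents that add atoms: none
Why: Stille cross-coupling of the alkenyl triflate installs the 1-ethoxyvinyl group at the same carbon and gives an electron-rich 2-alkoxy-1,3-diene; no stereocentre takes part.

Step 3
Reactants: 4 (3R,6R)-1-(1-ethoxyethenyl)-6-methyl-3-(prop-1-en-2-yl)cyclohex-1-ene; 5 methyl prop-2-ynoate
Product: 7 methyl (5R,8S)-4-ethoxy-5-methyl-8-(prop-1-en-2-yl)-5,6,7,8-tetrahydronaphthalene-1-carboxylate, via cyclohexadiene cycloadduct 6 (not isolated)
Conditions: 5 (1.5 equiv), toluene, 110 °C (sealed tube); then DDQ (1.2 equiv), 23 °C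
Reagents that add atoms: none
Why: Diels–Alder reaction in which the 2-ethoxy group and the ring-substituted diene terminus both direct the ester-bearing alkyne carbon to the ring CH terminus (ester para to the ether), and DDQ dehydrogenation of the 1,4-cyclohexadiene aromatises it; the two ring stereocentres are spectators and the transient C8a centre is destroyed.

Step 4
Reactants: 8 2-methylbut-3-en-2-ol
Product: 9 tert-butyl 2-methylbut-3-en-2-yl carbonate
Conditions: n-BuLi (1.05 equiv), THF, −78 °C; then Boc2O, −78 to 23 °C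
Reagents that add atoms: di-tert-butyl dicarbonate (Boc2O), CC(C)(C)OC(=O)OC(=O)OC(C)(C)C
Why: Acylation of the lithium tertiary alkoxide by the dicarbonate (carbonate formation) gives a stable tertiary allylic electrophile.

Step 5
Reactants: 7 methyl (5R,8S)-4-ethoxy-5-methyl-8-(prop-1-en-2-yl)-5,6,7,8-tetrahydronaphthalene-1-carboxylate; 9 tert-butyl 2-methylbut-3-en-2-yl carbonate
Product: 10 methyl (5R,8S)-4-ethoxy-5-methyl-8-[(2S)-6-methylhept-5-en-2-yl]-5,6,7,8-tetrahydronaphthalene-1-carboxylate
Conditions: Cu(OAc)2 (5 mol%), (S)-DTBM-SEGPHOS (5.5 mol%), (MeO)2MeSiH (3 equiv), THF, 40 °C, 9 (2.5 equiv) added over 8 h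
Reagents that add atoms: none
Why: Proposed new method: the ligated copper hydride formed from Cu(OAc)2, the bisphosphine and the silane adds across the 1,1-disubstituted alkene with copper on the terminal carbon and hydride delivered to one face of C2′ under ligand control (this sets the (2S) centre); the primary alkylcopper then attacks the unsubstituted alkene terminus of 9 in an SN2′ substitution (oxidative addition to an allyl species of trivalent copper, then reductive elimination) to give the linear prenyl chain, and the expelled tert-butyl carbonate loses CO2 to a copper tert-butoxide that the silane converts back to the hydride; the closest known reaction types are the CuH-catalysed anti-Markovnikov hydroamination and hydroboration of unactivated 1,1-disubstituted alkenes with this ligand class and the CuH-catalysed hydroallylation of vinylarenes with allylic phosphates, none of which has been shown for an unactivated 1,1-disubstituted alkene with an allylic carbonate.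

Step 6
Reactants: 10 methyl (5R,8S)-4-ethoxy-5-methyl-8-[(2S)-6-methylhept-5-en-2-yl]-5,6,7,8-tetrahydronaphthalene-1-carboxylate
Product: 11 methyl (5R,8S)-4-ethoxy-8-[(2S,5E)-7-hydroxy-6-methylhept-5-en-2-yl]-5-methyl-5,6,7,8-tetrahydronaphthalene-1-carboxylate
Conditions: SeO2 (0.3 equiv), t-BuOOH (3 equiv), salicylic acid (0.1 equiv), CH2Cl2, 23 °C
Reagents that add atoms: tert-butyl hydroperoxide, CC(C)(C)OO
Why: Riley allylic oxidation, in which an ene reaction at the (E)-methyl group and a [2,3]-sigmatropic shift return the alkene to its place and put oxygen on the terminal carbon, forms the C7′–O bond and gives the (E)-allylic alcohol selectively.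

Step 7
Reactants: 11 methyl (5R,8S)-4-ethoxy-8-[(2S,5E)-7-hydroxy-6-methylhept-5-en-2-yl]-5-methyl-5,6,7,8-tetrahydronaphthalene-1-carboxylate
Product: 12 methyl (5R,8S)-4-ethoxy-8-[(2S,6R)-7-hydroxy-6-methylheptan-2-yl]-5-methyl-5,6,7,8-tetrahydronaphthalene-1-carboxylate
Conditions: [Ir(cod)((4S,5S)-ThrePHOX)][B(3,5-(CF3)2C6H3)4] (1 mol%), H2 (50 bar), CH2Cl2, 23 °C
Reagents that add atoms: none
Why: Asymmetric hydrogenation of the trisubstituted allylic alcohol with an iridium phosphinite–oxazoline catalyst, where the catalyst selects the alkene face and the fixed E geometry turns that into the (6′R) methyl centre; no other reducible group is present.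

Step 8
Reactants: 12 methyl (5R,8S)-4-ethoxy-8-[(2S,6R)-7-hydroxy-6-methylheptan-2-yl]-5-methyl-5,6,7,8-tetrahydronaphthalene-1-carboxylate
Product: 14 (5R,8S)-4-hydroxy-8-[(2S,6R)-7-hydroxy-6-methylheptan-2-yl]-5-methyl-5,6,7,8-tetrahydronaphthalene-1-carboxylic acid, via phenol methyl ester 13 (not isolated)
Conditions: BBr3 (4 equiv), CH2Cl2, −78 to 0 °C; H2O quench; then LiOH (6 equiv), THF/MeOH/H2O, 50 °C; 1 M HCl
Reagents that add atoms: lithium hydroxide, [Li+].[OH-]
Why: Lewis-acid cleavage of the aryl ethyl ether (bromide SN2 on the boron-activated ether) followed by saponification of the methyl ester frees phenol and acid; the molecule has no alkene at this stage and no stereocentre is touched.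

Step 9
Reactants: 14 (5R,8S)-4-hydroxy-8-[(2S,6R)-7-hydroxy-6-methylheptan-2-yl]-5-methyl-5,6,7,8-tetrahydronaphthalene-1-carboxylic acid; 15 4-methylpent-3-enoic acid
Product: 16 (5R,8S)-4-hydroxy-5-methyl-8-[(2S,6R)-6-methyl-7-[(4-methylpent-3-enoyl)oxy]heptan-2-yl]-5,6,7,8-tetrahydronaphthalene-1-carboxylic acid
Conditions: 15 (3 equiv), immobilised Candida antarctica lipase B (Novozym 435), 4 Å molecular sieves, toluene/2-MeTHF, 45 °C
Reagents that add atoms: none
Why: Lipase-catalysed esterification through a serine acyl-enzyme transfers the acyl group only to the unhindered primary aliphatic hydroxyl, because phenols and ortho-substituted benzoic acids are not substrates, and the neutral conditions keep the β,γ-alkene out of conjugation; no stereocentre is affected.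

**Compound list**
1 | (2R,5R)-2-methyl-5-(prop-1-en-2-yl)cyclohexan-1-one (trans-dihydrocarvone) | C[C@@H]1CC[C@@H](C(C)=C)CC1=O | starting material
2 | (3R,6R)-6-methyl-3-(prop-1-en-2-yl)cyclohex-1-en-1-yl trifluoromethanesulfonate | C[C@@H]1CC[C@@H](C(C)=C)C=C1OS(=O)(=O)C(F)(F)F | intermediate
3 | tributyl(1-ethoxyethenyl)stannane | CCCC[Sn](CCCC)(CCCC)C(=C)OCC | starting material
4 | (3R,6R)-1-(1-ethoxyethenyl)-6-methyl-3-(prop-1-en-2-yl)cyclohex-1-ene | C[C@@H]1CC[C@@H](C(C)=C)C=C1C(=C)OCC | intermediate
5 | methyl prop-2-ynoate (methyl propiolate) | C#CC(=O)OC | starting material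
6 | methyl (5R,8R)-4-ethoxy-5-methyl-8-(prop-1-en-2-yl)-3,5,6,7,8,8a-hexahydronaphthalene-1-carboxylate (C8a not controlled) | C=C(C)[C@@H]1CC[C@@H](C)C2=C(OCC)CC=C(C(=O)OC)C21 | intermediate
7 | methyl (5R,8S)-4-ethoxy-5-methyl-8-(prop-1-en-2-yl)-5,6,7,8-tetrahydronaphthalene-1-carboxylate | C=C(C)[C@@H]1CC[C@@H](C)c2c(OCC)ccc(C(=O)OC)c21 | intermediate
8 | 2-methylbut-3-en-2-ol | C=CC(C)(C)O | starting material
9 | tert-butyl 2-methylbut-3-en-2-yl carbonate | C=CC(C)(C)OC(=O)OC(C)(C)C | intermediate
10 | methyl (5R,8S)-4-ethoxy-5-methyl-8-[(2S)-6-methylhept-5-en-2-yl]-5,6,7,8-tetrahydronaphthalene-1-carboxylate | CC(C)=CCC[C@H](C)[C@@H]1CC[C@@H](C)c2c(OCC)ccc(C(=O)OC)c21 | intermediate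
11 | methyl (5R,8S)-4-ethoxy-8-[(2S,5E)-7-hydroxy-6-methylhept-5-en-2-yl]-5-methyl-5,6,7,8-tetrahydronaphthalene-1-carboxylate | OC/C(C)=C/CC[C@H](C)[C@@H]1CC[C@@H](C)c2c(OCC)ccc(C(=O)OC)c21 | intermediate
12 | methyl (5R,8S)-4-ethoxy-8-[(2S,6R)-7-hydroxy-6-methylheptan-2-yl]-5-methyl-5,6,7,8-tetrahydronaphthalene-1-carboxylate | OC[C@H](C)CCC[C@H](C)[C@@H]1CC[C@@H](C)c2c(OCC)ccc(C(=O)OC)c21 | intermediate
13 | methyl (5R,8S)-4-hydroxy-8-[(2S,6R)-7-hydroxy-6-methylheptan-2-yl]-5-methyl-5,6,7,8-tetrahydronaphthalene-1-carboxylate | OC[C@H](C)CCC[C@H](C)[C@@H]1CC[C@@H](C)c2c(O)ccc(C(=O)OC)c21 | intermediate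
14 | (5R,8S)-4-hydroxy-8-[(2S,6R)-7-hydroxy-6-methylheptan-2-yl]-5-methyl-5,6,7,8-tetrahydronaphthalene-1-carboxylic acid | OC[C@H](C)CCC[C@H](C)[C@@H]1CC[C@@H](C)c2c(O)ccc(C(=O)O)c21 | intermediate
15 | 4-methylpent-3-enoic acid | CC(C)=CCC(=O)O | starting material
16 | (5R,8S)-4-hydroxy-5-methyl-8-[(2S,6R)-6-methyl-7-[(4-methylpent-3-enoyl)oxy]heptan-2-yl]-5,6,7,8-tetrahydronaphthalene-1-carboxylic acid | CC(C)=CCC(=O)OC[C@H](C)CCC[C@H](C)[C@@H]1CC[C@@H](C)c2c(O)ccc(C(=O)O)c21 | target

**Step count**
Total steps: 9. Longest linear sequence: 8 steps (1 → 2 → 4 → 7 → 10 → 11 → 12 → 14 → 16); step 4 is a one-step side branch.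

**Three steps most likely to fail**

1. The hydroallylation (step 5, the proposed new step). Likely failure modes are direct reduction of carbonate 9 by the copper hydride, slow hydrocupration of the hindered alkene next to the peri ester, and a mismatch between ligand control and the substrate's own facial bias. The fallback uses known chemistry, sets out from 7 and comes back at 10. Copper-hydride hydroboration of the 1,1-disubstituted alkene (Cu(OAc)2, DTBM-SEGPHOS of the required handedness, HBpin, THF, 40 °C) gives methyl (5R,8S)-4-ethoxy-5-methyl-8-[(2S)-1-(4,4,5,5-tetramethyl-1,3,2-dioxaborolan-2-yl)propan-2-yl]-5,6,7,8-tetrahydronaphthalene-1-carboxylate F1, whose C2′ epimers can be separated if selectivity is incomplete. Matteson homologation (BrCH2Cl, n-BuLi, THF, −78 to 23 °C) inserts one methylene and gives methyl (5R,8S)-4-ethoxy-5-methyl-8-[(2S)-4-(4,4,5,5-tetramethyl-1,3,2-dioxaborolan-2-yl)butan-2-yl]-5,6,7,8-tetrahydronaphthalene-1-carboxylate F2. Suzuki–Miyaura coupling of this primary boronate with 1-bromo-2-methylprop-1-ene (Pd(OAc)2, RuPhos, K3PO4, toluene/H2O, 90 °C) then gives 10.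

2. The hydrogenation (step 7). Purely alkyl-substituted 2-methylallylic alcohols give lower selectivity than aryl-substituted ones with iridium catalysts, and the C6′ epimers would be hard to separate. The fallback moves the stereo-determining reduction to the carboxylic acid oxidation level, sets out from 11 and comes back at 12. Oxidation of the allylic alcohol to the acid (TEMPO, NaOCl, NaClO2, MeCN/phosphate buffer) gives (2E,6S)-6-[(1S,4R)-5-ethoxy-8-(methoxycarbonyl)-4-methyl-1,2,3,4-tetrahydronaphthalen-1-yl]-2-methylhept-2-enoic acid F3. Carboxylate-directed hydrogenation with Ru(OAc)2[(R)-H8-BINAP] (H2, MeOH), a well-established substrate class, gives (2R,6S)-6-[(1S,4R)-5-ethoxy-8-(methoxycarbonyl)-4-methyl-1,2,3,4-tetrahydronaphthalen-1-yl]-2-methylheptanoic acid F4. BH3·THF then reduces the aliphatic acid, not the aryl ester, to 12.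

3. The enzymatic esterification (step 9). The hydroxy acid may be a poor or poorly soluble lipase substrate, or conversion may stall. The fallback replaces enzyme selectivity by a protect–esterify–deprotect sequence, sets out from 14 and comes back at 16. Allyl bromide and K2CO3 in DMF alkylate only the phenol and the carboxylic acid and give prop-2-en-1-yl (5R,8S)-8-[(2S,6R)-7-hydroxy-6-methylheptan-2-yl]-5-methyl-4-(prop-2-en-1-yloxy)-5,6,7,8-tetrahydronaphthalene-1-carboxylate F5. Steglich esterification with 15 (EDC·HCl, catalytic DMAP, CH2Cl2, 0 °C) gives prop-2-en-1-yl (5R,8S)-5-methyl-8-[(2S,6R)-6-methyl-7-[(4-methylpent-3-enoyl)oxy]heptan-2-yl]-4-(prop-2-en-1-yloxy)-5,6,7,8-tetrahydronaphthalene-1-carboxylate F6. Pd(PPh3)4 with morpholine in THF at 23 °C removes both allyl groups under neutral conditions and gives 16.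

**Further compounds**
F1 | step 5 | methyl (5R,8S)-4-ethoxy-5-methyl-8-[(2S)-1-(4,4,5,5-tetramethyl-1,3,2-dioxaborolan-2-yl)propan-2-yl]-5,6,7,8-tetrahydronaphthalene-1-carboxylate | CC1(C)OB(C[C@H](C)[C@@H]2CC[C@@H](C)c3c(OCC)ccc(C(=O)OC)c32)OC1(C)C
F2 | step 5 | methyl (5R,8S)-4-ethoxy-5-methyl-8-[(2S)-4-(4,4,5,5-tetramethyl-1,3,2-dioxaborolan-2-yl)butan-2-yl]-5,6,7,8-tetrahydronaphthalene-1-carboxylate | CC1(C)OB(CC[C@H](C)[C@@H]2CC[C@@H](C)c3c(OCC)ccc(C(=O)OC)c32)OC1(C)C
F3 | step 7 | (2E,6S)-6-[(1S,4R)-5-ethoxy-8-(methoxycarbonyl)-4-methyl-1,2,3,4-tetrahydronaphthalen-1-yl]-2-methylhept-2-enoic acid | OC(=O)/C(C)=C/CC[C@H](C)[C@@H]1CC[C@@H](C)c2c(OCC)ccc(C(=O)OC)c21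
F4 | step 7 | (2R,6S)-6-[(1S,4R)-5-ethoxy-8-(methoxycarbonyl)-4-methyl-1,2,3,4-tetrahydronaphthalen-1-yl]-2-methylheptanoic acid | OC(=O)[C@H](C)CCC[C@H](C)[C@@H]1CC[C@@H](C)c2c(OCC)ccc(C(=O)OC)c21
F5 | step 9 | prop-2-en-1-yl (5R,8S)-8-[(2S,6R)-7-hydroxy-6-methylheptan-2-yl]-5-methyl-4-(prop-2-en-1-yloxy)-5,6,7,8-tetrahydronaphthalene-1-carboxylate | OC[C@H](C)CCC[C@H](C)[C@@H]1CC[C@@H](C)c2c(OCC=C)ccc(C(=O)OCC=C)c21
F6 | step 9 | prop-2-en-1-yl (5R,8S)-5-methyl-8-[(2S,6R)-6-methyl-7-[(4-methylpent-3-enoyl)oxy]heptan-2-yl]-4-(prop-2-en-1-yloxy)-5,6,7,8-tetrahydronaphthalene-1-carboxylate | CC(C)=CCC(=O)OC[C@H](C)CCC[C@H](C)[C@@H]1CC[C@@H](C)c2c(OCC=C)ccc(C(=O)OCC=C)c21
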